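**Retrosynthetic overview**

1. Ring A numbering used throughout: C1 (C=O), C2 (=CH), C3 (C–Et), C4 (CH–OH), C5 (epoxide CH), C6 (epoxide C carrying the farnesyl chain).
2. Target ⇐ its C4 triethylsilyl ether ⇐ an acyclic 6-chloro-5-oxo aldehyde: the C5–C6 bond and the C5–O–C6 bridge are made together by an intramolecular Darzens condensation, then E1cB loss of a C3 silanolate gives the C2=C3 enone.
3. Cascade precursor ⇐ C6 chlorination and C5 oxidation of the aldol adduct (C2–C3 bond) of farnesylacetone with an ethyl ketone made from methyl (S)-glycerate.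
4. Stereochemistry: C4 comes from (S)-glycerate; C5 and C6 are set relative to C4 in the ring closure.
5. Ring order: no ring until the key step, in which the carbocycle (ring A) and the oxirane form in the same flask.

Assumption: methyl (S)-glycerate and (5E,9E)-farnesylacetone are bought as single isomers.

**Route**

Step 1
Reactants: 1 methyl (S)-2,3-dihydroxypropanoate
Product: 2 methyl (S)-2,3-bis(triethylsilyloxy)propanoate
Conditions: Et3SiCl, imidazole, DMF, 0 °C → rt
Reagents that add atoms: chlorotriethylsilane, CC[Si](CC)(CC)Cl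
Why: Silyl ether formation on both hydroxyl groups touches no stereocentre, so the glycerate centre (future C4) is carried on unchanged.

Step 2
Reactants: 2 methyl (S)-2,3-bis(triethylsilyloxy)propanoate
Product: 4 (S)-1,2-bis(triethylsilyloxy)pentan-3-one, via Weinreb amide 3 (not isolated)
Conditions: MeNH(OMe)·HCl, i-PrMgCl, THF, −20 °C; then EtMgBr, 0 °C; aq. NH4Cl
Reagents that add atoms: ethylmagnesium bromide, CC[Mg]Br
Why: Weinreb ketone synthesis run through the amide made in the flask: the chelated tetrahedral magnesium adduct stops the Grignard addition at the ketone and the α-stereocentre is never enolised.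

Step 3
Reactants: 5 (5E,9E)-6,10,14-trimethylpentadeca-5,9,13-trien-2-one (farnesylacetone); 4 (S)-1,2-bis(triethylsilyloxy)pentan-3-one
Product: 8 (2S,3R,8E,12E)-3-ethyl-9,13,17-trimethyl-1,2,3-tris(triethylsilyloxy)octadeca-8,12,16-trien-5-one, via lithium enolate 6 (not isolated), via lithium aldolate 7 (not isolated)
Conditions: 5, LiN(i-Pr)2, THF, −78 °C; then 4, −78 °C; then Et3SiOTf, −78 → −40 °C
Reagents that add atoms: triethylsilyl trifluoromethanesulfonate, CC[Si](CC)(CC)OS(=O)(=O)C(F)(F)F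
Why: Kinetic enolisation of the methyl ketone at CH3 followed by aldol addition to the activated α-silyloxy ketone (Felkin–Anh, attack anti to the C4–O bond, major 3R) forms the C2–C3 bond, and cold O-silylation of the aldolate blocks retro-aldol cleavage; the C3 centre is erased in step 6, so its ratio does not matter for the target.

Step 4
Reactants: 8 (2S,3R,8E,12E)-3-ethyl-9,13,17-trimethyl-1,2,3-tris(triethylsilyloxy)octadeca-8,12,16-trien-5-one
Product: 10 (2S,3R,6RS,8E,12E)-6-chloro-3-ethyl-9,13,17-trimethyl-1,2,3-tris(triethylsilyloxy)octadeca-8,12,16-trien-5-one, via lithium enolate 9 (not isolated)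
Conditions: LiN(i-Pr)2, THF, −78 °C; then NCS, −78 °C; aq. NH4Cl
Reagents that add atoms: N-chlorosuccinimide, O=C1CCC(=O)N1Cl
Why: Kinetic deprotonation takes the unhindered C6 methylene rather than the neopentyl C2 methylene and the enolate is chlorinated by NCS (electrophilic α-halogenation of an enolate); both C6 epimers are usable because C6 is enolised again in step 6.

Step 5
Reactants: 10 (2S,3R,6RS,8E,12E)-6-chloro-3-ethyl-9,13,17-trimethyl-1,2,3-tris(triethylsilyloxy)octadeca-8,12,16-trien-5-one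
Product: 11 (2R,3R,6RS,8E,12E)-6-chloro-3-ethyl-9,13,17-trimethyl-5-oxo-2,3-bis(triethylsilyloxy)octadeca-8,12,16-trienal
Conditions: (COCl)2, DMSO, CH2Cl2, −78 → −30 °C; then Et3N, −78 → 0 °C
Reagents that add atoms: none
Why: Swern oxidation under which a primary triethylsilyl ether is converted directly into the aldehyde while the secondary and tertiary silyl ethers stay in place, and the hindered α-silyloxy aldehyde is not epimerised by Et3N at low temperature.

Step 6
Reactants: 11 (2R,3R,6RS,8E,12E)-6-chloro-3-ethyl-9,13,17-trimethyl-5-oxo-2,3-bis(triethylsilyloxy)octadeca-8,12,16-trienal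
Product: 15 (1R,5R,6R)-4-ethyl-5-(triethylsilyloxy)-1-[(2E,6E)-3,7,11-trimethyldodeca-2,6,10-trien-1-yl]-7-oxabicyclo[4.1.0]hept-3-en-2-one, via potassium chloro enolate 12 (not isolated), via potassium chlorohydrinate 13 (not isolated), via bis-silyl epoxy ketone 14 (not isolated)
Conditions: KN(SiMe3)2 (1.05 equiv), THF, −78 → −30 °C; then KN(SiMe3)2 (1.05 equiv), −78 → −20 °C; aq. NH4Cl
Reagents that add atoms: none
Why: Intramolecular Darzens condensation (Robinson-type 6-enolendo aldol, then chlorohydrinate closure): the C6 chloro enolate adds reversibly to the C5 aldehyde anti to the C4–O bond (Felkin–Anh) through a chair with Et and the side-chain CH2 equatorial, only the adduct with axial O5 anti-periplanar to axial Cl can close, so the epoxide forms cis to the C4 silyloxy group and C5 and C6 are both set from C4 (5R,6R by ring A numbering); the second equivalent of base then expels the axial C3 silanolate by E1cB to give the enone.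

Step 7
Reactants: 15 (1R,5R,6R)-4-ethyl-5-(triethylsilyloxy)-1-[(2E,6E)-3,7,11-trimethyldodeca-2,6,10-trien-1-yl]-7-oxabicyclo[4.1.0]hept-3-en-2-one
Product: 16 (1R,5R,6R)-4-ethyl-5-hydroxy-1-[(2E,6E)-3,7,11-trimethyldodeca-2,6,10-trien-1-yl]-7-oxabicyclo[4.1.0]hept-3-en-2-one
Conditions: HF·pyridine, pyridine, THF, 0 °C
Reagents that add atoms: none
Why: Fluoride-mediated cleavage of the secondary triethylsilyl ether under buffered, non-basic conditions leaves the epoxy enone, the C4 stereocentre and the triene side chain untouched.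

**Compound list**

1 | methyl (S)-2,3-dihydroxypropanoate (methyl L-glycerate) | COC(=O)[C@@H](O)CO | starting material
2 | methyl (S)-2,3-bis(triethylsilyloxy)propanoate | COC(=O)[C@@H](O[Si](CC)(CC)CC)CO[Si](CC)(CC)CC | intermediate
3 | (S)-N-methoxy-N-methyl-2,3-bis(triethylsilyloxy)propanamide (Weinreb amide) | CON(C)C(=O)[C@@H](O[Si](CC)(CC)CC)CO[Si](CC)(CC)CC | intermediate (not isolated)
4 | (S)-1,2-bis(triethylsilyloxy)pentan-3-one | CCC(=O)[C@@H](O[Si](CC)(CC)CC)CO[Si](CC)(CC)CC | intermediate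
5 | (5E,9E)-6,10,14-trimethylpentadeca-5,9,13-trien-2-one (farnesylacetone) | CC(=O)CC/C=C(\C)CC/C=C(\C)CCC=C(C)C | starting material
6 | lithium (5E,9E)-6,10,14-trimethylpentadeca-1,5,9,13-tetraen-2-olate (CH3-side enolate of 5) | [Li]OC(=C)CC/C=C(\C)CC/C=C(\C)CCC=C(C)C | intermediate (not isolated)
7 | lithium (2S,3R,8E,12E)-3-ethyl-9,13,17-trimethyl-5-oxo-1,2-bis(triethylsilyloxy)octadeca-8,12,16-trien-3-olate (aldolate) | CC[C@](CC(=O)CC/C=C(\C)CC/C=C(\C)CCC=C(C)C)(O[Li])[C@@H](O[Si](CC)(CC)CC)CO[Si](CC)(CC)CC | intermediate (not isolated)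
8 | (2S,3R,8E,12E)-3-ethyl-9,13,17-trimethyl-1,2,3-tris(triethylsilyloxy)octadeca-8,12,16-trien-5-one (major C3 epimer) | CC[C@](CC(=O)CC/C=C(\C)CC/C=C(\C)CCC=C(C)C)(O[Si](CC)(CC)CC)[C@@H](O[Si](CC)(CC)CC)CO[Si](CC)(CC)CC | intermediate
9 | lithium enolate of 8 at C6 (C5=C6 enolate by chain numbering, geometry not defined) | CC[C@](CC(O[Li])=CC/C=C(\C)CC/C=C(\C)CCC=C(C)C)(O[Si](CC)(CC)CC)[C@@H](O[Si](CC)(CC)CC)CO[Si](CC)(CC)CC | intermediate (not isolated)
10 | (2S,3R,6RS,8E,12E)-6-chloro-3-ethyl-9,13,17-trimethyl-1,2,3-tris(triethylsilyloxy)octadeca-8,12,16-trien-5-one | CC[C@](CC(=O)C(Cl)C/C=C(\C)CC/C=C(\C)CCC=C(C)C)(O[Si](CC)(CC)CC)[C@@H](O[Si](CC)(CC)CC)CO[Si](CC)(CC)CC | intermediate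
11 | (2R,3R,6RS,8E,12E)-6-chloro-3-ethyl-9,13,17-trimethyl-5-oxo-2,3-bis(triethylsilyloxy)octadeca-8,12,16-trienal | CC[C@](CC(=O)C(Cl)C/C=C(\C)CC/C=C(\C)CCC=C(C)C)(O[Si](CC)(CC)CC)[C@@H](O[Si](CC)(CC)CC)C=O | intermediate
12 | potassium enolate of 11 at the chlorinated carbon (geometry not defined) | CC[C@](CC(O[K])=C(Cl)C/C=C(\C)CC/C=C(\C)CCC=C(C)C)(O[Si](CC)(CC)CC)[C@@H](O[Si](CC)(CC)CC)C=O | intermediate (not isolated)
13 | potassium alkoxide of (3R,4S,5R,6S)-6-chloro-3-ethyl-5-hydroxy-3,4-bis(triethylsilyloxy)-6-[(2E,6E)-farnesyl]cyclohexan-1-one (ring A numbering; O3, O4, O5 all cis, Cl trans to O5) | CC[C@@]1(O[Si](CC)(CC)CC)CC(=O)[C@](Cl)(C/C=C(\C)CC/C=C(\C)CCC=C(C)C)[C@H](O[K])[C@@H]1O[Si](CC)(CC)CC | intermediate (not isolated)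
14 | (1R,4R,5S,6R)-4-ethyl-4,5-bis(triethylsilyloxy)-1-[(2E,6E)-3,7,11-trimethyldodeca-2,6,10-trien-1-yl]-7-oxabicyclo[4.1.0]heptan-2-one | CC[C@@]1(O[Si](CC)(CC)CC)CC(=O)[C@]2(C/C=C(\C)CC/C=C(\C)CCC=C(C)C)O[C@@H]2[C@@H]1O[Si](CC)(CC)CC | intermediate (not isolated)
15 | (1R,5R,6R)-4-ethyl-5-(triethylsilyloxy)-1-[(2E,6E)-3,7,11-trimethyldodeca-2,6,10-trien-1-yl]-7-oxabicyclo[4.1.0]hept-3-en-2-one | CCC1=CC(=O)[C@]2(C/C=C(\C)CC/C=C(\C)CCC=C(C)C)O[C@@H]2[C@@H]1O[Si](CC)(CC)CC | intermediate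
16 | (1R,5R,6R)-4-ethyl-5-hydroxy-1-[(2E,6E)-3,7,11-trimethyldodeca-2,6,10-trien-1-yl]-7-oxabicyclo[4.1.0]hept-3-en-2-one (CID44566894) | CCC1=CC(=O)[C@]2(C/C=C(\C)CC/C=C(\C)CCC=C(C)C)O[C@@H]2[C@@H]1O | target

**Totals and risks**

Total steps: 7. Longest linear sequence: 7 (1 → 16); 5 enters at step 3.

The three steps most likely to fail:

Step 6 (Darzens/E1cB cascade). The base can epimerise C4 of the aldehyde, trigger silyl migration between O4 and O5, or start the E1cB before ring closure; the cis relation between the epoxide and the C4 oxygen rests on a conformational argument only. Fallback: from 10, a second enolate chlorination (LiN(i-Pr)2, then NCS) gives the 6,6-dichloro ketone F1, and Swern oxidation as in step 5 gives the dichloro keto aldehyde F2. SmI2 (2 equiv, THF, −78 °C) then generates the chloro enolate reductively, without base, and Reformatsky-type closure gives the ring A chlorohydrin F3. Deprotonation of F3 with KN(SiMe3)2 gives 13 and the route continues to 15.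

Step 3 (ketone–ketone aldol). Proton transfer between the enolate and 4, retro-aldol before silylation, and some enolisation of 5 on the CH2 side can all lower the yield. Fallback: from 5, condensation with 1,1-dimethylhydrazine gives the N,N-dimethylhydrazone F4. Its aza-enolate (n-BuLi, THF, −78 °C, metalation at CH3) adds to 4 and Et3SiOTf caps the alkoxide to give the silylated hydrazone adduct F5. CuCl2 in aqueous THF (pH 7) cleaves the hydrazone and returns 8.

Step 4 (enolate chlorination). Proton exchange between 9 and 10 can lead to dichlorination, and any C2-side enolate would eliminate the C3 silanolate. Fallback: from 4, using a nucleophile in which only C6 is acidic. Allyl acetoacetate is C-alkylated with (2E,6E)-farnesyl bromide (K2CO3, acetone) to give allyl 2-farnesylacetoacetate F6. Its dianion (NaH, then n-BuLi) adds through the methyl terminus to 4 and Et3SiOTf gives the silylated keto ester F7. NCS with catalytic Et3N chlorinates the doubly activated carbon to give the chloro keto ester F8. Pd(PPh3)4, HCO2H and Et3N remove the allyl ester with decarboxylation and return 10.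

**Further compounds**

F1 | step 6 | (2S,3R,8E,12E)-6,6-dichloro-3-ethyl-9,13,17-trimethyl-1,2,3-tris(triethylsilyloxy)octadeca-8,12,16-trien-5-one | CC[C@](CC(=O)C(Cl)(Cl)C/C=C(\C)CC/C=C(\C)CCC=C(C)C)(O[Si](CC)(CC)CC)[C@@H](O[Si](CC)(CC)CC)CO[Si](CC)(CC)CC
F2 | step 6 | (2R,3R,8E,12E)-6,6-dichloro-3-ethyl-9,13,17-trimethyl-5-oxo-2,3-bis(triethylsilyloxy)octadeca-8,12,16-trienal | CC[C@](CC(=O)C(Cl)(Cl)C/C=C(\C)CC/C=C(\C)CCC=C(C)C)(O[Si](CC)(CC)CC)[C@@H](O[Si](CC)(CC)CC)C=O
F3 | step 6 | (3R,4S,5R,6S)-6-chloro-3-ethyl-5-hydroxy-3,4-bis(triethylsilyloxy)-6-[(2E,6E)-farnesyl]cyclohexan-1-one (ring A numbering) | CC[C@@]1(O[Si](CC)(CC)CC)CC(=O)[C@](Cl)(C/C=C(\C)CC/C=C(\C)CCC=C(C)C)[C@H](O)[C@@H]1O[Si](CC)(CC)CC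
F4 | step 3 | (5E,9E)-6,10,14-trimethylpentadeca-5,9,13-trien-2-one N,N-dimethylhydrazone | CC(=NN(C)C)CC/C=C(\C)CC/C=C(\C)CCC=C(C)C
F5 | step 3 | N,N-dimethylhydrazone of 8 (2S,3R,8E,12E) | CC[C@](CC(=NN(C)C)CC/C=C(\C)CC/C=C(\C)CCC=C(C)C)(O[Si](CC)(CC)CC)[C@@H](O[Si](CC)(CC)CC)CO[Si](CC)(CC)CC
F6 | step 4 | allyl (4E,8E)-2-acetyl-5,9,13-trimethyltetradeca-4,8,12-trienoate (allyl 2-farnesylacetoacetate) | CC(=O)C(C/C=C(\C)CC/C=C(\C)CCC=C(C)C)C(=O)OCC=C
F7 | step 4 | allyl (4E,8E)-2-[(3R,4S)-3-ethyl-3,4,5-tris(triethylsilyloxy)pentanoyl]-5,9,13-trimethyltetradeca-4,8,12-trienoate | CC[C@](CC(=O)C(C/C=C(\C)CC/C=C(\C)CCC=C(C)C)C(=O)OCC=C)(O[Si](CC)(CC)CC)[C@@H](O[Si](CC)(CC)CC)CO[Si](CC)(CC)CC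
F8 | step 4 | allyl (4E,8E)-2-chloro-2-[(3R,4S)-3-ethyl-3,4,5-tris(triethylsilyloxy)pentanoyl]-5,9,13-trimethyltetradeca-4,8,12-trienoate | CC[C@](CC(=O)C(Cl)(C/C=C(\C)CC/C=C(\C)CCC=C(C)C)C(=O)OCC=C)(O[Si](CC)(CC)CC)[C@@H](O[Si](CC)(CC)CC)CO[Si](CC)(CC)CC
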